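**Plan**
- Retrosynthesis first cuts both bonds of the bridging CH2 (chromene C8–CH2 and CH2–pyranone C3). This gives chromene 11, pyranone 16 and a one-carbon iminium salt.
- Chromene 11 is then cut at C4–C4a and C2–C3 of the pyran ring. The C3=C4 unit becomes acetylene; the rest is a 2-aryloxy-2-methylpropanoic acid, used as its N-acyloxyphthalimide 9.
- Enabling feature: C2 of the pyran ring is a fully substituted carbon on the ring oxygen O1, so it can be released as a tertiary α-aryloxyalkyl radical from a carboxyl group. In 9 the benzene ring carries O1 para to the isobutyryl group, so its two C–H positions ortho to O1 are equivalent and only the 6-acyl-5,7-dihydroxychromene can form.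
- Forward order: the benzene ring of phloroglucinol is acylated and O-alkylated (steps 1–4), the pyran ring is closed by radical annulation (step 5), the pyranone ring is built separately from pentan-3-one and malonyl dichloride (steps 6–7), and the halves are joined through CH2 (step 8).
- Stereochemistry: the target has no stereocenter; its only non-aromatic double bond (C3=C4) lies in the pyran ring and is necessarily cis.

Key step: step 5

Step 1
Reactants: 1 phloroglucinol; 2 2-methylpropanoyl chloride
Product: 3 2-methyl-1-(2,4,6-trihydroxyphenyl)propan-1-one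
Conditions: AlCl3 (4 equiv), CH2Cl2/PhNO2, 0 °C to 40 °C; then ice/aq. HCl
Reagents that add atoms: 2-methylpropanoyl chloride (2), CC(C)C(Cl)=O
Why: Friedel–Crafts acylation of the electron-rich triphenol; the aluminium-complexed aryl ketone is deactivated, so acylation should stop after one acyl group.

Step 2
Reactants: 3 2-methyl-1-(2,4,6-trihydroxyphenyl)propan-1-one; 4 ethyl 2-bromo-2-methylpropanoate
Product: 5 ethyl 2-[3,5-dihydroxy-4-(2-methylpropanoyl)phenoxy]-2-methylpropanoate
Conditions: K2CO3 (1.1 equiv), 4 (2 equiv), DMF, 60 °C
Reagents that add atoms: ethyl 2-bromo-2-methylpropanoate (4), CCOC(=O)C(C)(C)Br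
Why: Williamson-type O-alkylation (the fibrate ether synthesis); the hydroxyl para to the ketone is the most acidic and the only one not chelated to the carbonyl, so one equivalent of carbonate should deliver its phenoxide alone to the tertiary α-bromo ester.

Step 3
Reactants: 5 ethyl 2-[3,5-dihydroxy-4-(2-methylpropanoyl)phenoxy]-2-methylpropanoate; 6 lithium hydroxide
Product: 7 2-[3,5-dihydroxy-4-(2-methylpropanoyl)phenoxy]-2-methylpropanoic acid
Conditions: LiOH·H2O (5 equiv), THF/MeOH/H2O, 50 °C, argon; then 1 M HCl
Reagents that add atoms: lithium hydroxide (6), [Li+].[OH-]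
Why: Saponification of the ethyl ester; the tertiary aryl ether, the aryl ketone and the phenols (as phenoxides, under argon) should be stable to aqueous hydroxide.

Step 4
Reactants: 7 2-[3,5-dihydroxy-4-(2-methylpropanoyl)phenoxy]-2-methylpropanoic acid; 8 N-hydroxyphthalimide
Product: 9 1,3-dioxoisoindolin-2-yl 2-[3,5-dihydroxy-4-(2-methylpropanoyl)phenoxy]-2-methylpropanoate
Conditions: N,N'-diisopropylcarbodiimide (1.1 equiv), DMAP (0.1 equiv), CH2Cl2, 0 °C to rt
Reagents that add atoms: N-hydroxyphthalimide (8), ON1C(=O)c2ccccc2C1=O
Why: Carbodiimide (Steglich-type) esterification; the acidic N–OH of 8 should be acylated far faster than the two phenols, which are hindered and hydrogen-bonded to the ketone.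

Step 5
Reactants: 9 1,3-dioxoisoindolin-2-yl 2-[3,5-dihydroxy-4-(2-methylpropanoyl)phenoxy]-2-methylpropanoate; 10 acetylene
Product: 11 1-(5,7-dihydroxy-2,2-dimethyl-2H-chromen-6-yl)-2-methylpropan-1-one
Conditions: fac-Ir(ppy)3 (tris(2-phenylpyridinato)iridium, 1 mol%), acetylene (1 atm, balloon, saturated solution), degassed DMSO, blue LEDs (450 nm), 25 °C
Reagents that add atoms: acetylene (10), C#C
Why: Proposed new method: photoexcited fac-Ir(ppy)3 should transfer one electron to the N-acyloxyphthalimide of 9, whose N–O cleavage and loss of CO2 give the tertiary α-aryloxyalkyl radical at the future C2; this nucleophilic radical should add to acetylene (forming C2–C3), the resulting vinyl radical at C4 should attack the ring carbon ortho to the ether oxygen (forming C4–C4a), and oxidation of the cyclohexadienyl radical by the tetravalent iridium species (or by a further molecule of 9 in a chain) with loss of a proton to phthalimide anion should restore the arene in a redox-neutral cycle. The closest known reaction types are the decarboxylative radical (4+2) annulation of N-arylglycine derivatives with alkynes to quinolines, the (4+2) radical annulation of redox-active esters of aryloxyacetic acids with alkenes to chromans, and the vinyl-radical ortho closure of aryl propargyl ethers to 2H-chromenes. The pyran ring closes in the 6-endo-trig mode on the arene; the competing 5-exo ipso attack is expected to be reversible and unproductive, because fragmentation of the spiro radical would need an alkoxyl radical. No stereocenter is formed, and the C3=C4 double bond is cis by ring constraint. The step needs site selectivity on the arene and chemoselectivity over the phenols and the product alkene: the two C–H positions ortho to the ether oxygen of 9 are equivalent by symmetry, so only one chromene can form, the phenolic O–H bonds are tied up by the ketone hydrogen bond and by DMSO, and the product alkene is shielded by the geminal methyl groups and polarity-mismatched for a nucleophilic radical.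

Step 6
Reactants: 12 pentan-3-one; 13 trimethylsilyl trifluoromethanesulfonate
Product: 14 (Z)-trimethyl(pent-2-en-3-yloxy)silane
Conditions: TMSOTf (1.1 equiv), Et3N (1.3 equiv), CH2Cl2, 0 °C; distillation
Reagents that add atoms: trimethylsilyl trifluoromethanesulfonate (13), C[Si](C)(C)OS(=O)(=O)C(F)(F)F
Why: Soft enolization and O-silylation of a symmetric ketone should give one regioisomeric silyl enol ether; its double-bond geometry (Z expected to predominate) is lost in step 7.

Step 7
Reactants: 14 (Z)-trimethyl(pent-2-en-3-yloxy)silane; 15 malonyl dichloride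
Product: 16 6-ethyl-4-hydroxy-5-methyl-2H-pyran-2-one
Conditions: Et2O, −20 °C to rt
Reagents that add atoms: malonyl dichloride (15), ClC(=O)CC(Cl)=O
Why: C-acylation of the silyl enol ether by one acid chloride group, then lactonization of the enolized 1,3-diketone onto the second (6-exo-trig acyl substitution), is the established malonyl dichloride route to 4-hydroxy-2-pyranones and places ethyl at C6 and methyl at C5.

Step 8
Reactants: 11 1-(5,7-dihydroxy-2,2-dimethyl-2H-chromen-6-yl)-2-methylpropan-1-one; 17 N,N-dimethylmethyleneiminium iodide (Eschenmoser's salt); 16 6-ethyl-4-hydroxy-5-methyl-2H-pyran-2-one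
Product: 20 6-ethyl-3-{[5,7-dihydroxy-2,2-dimethyl-6-(2-methylpropanoyl)-2H-chromen-8-yl]methyl}-4-hydroxy-5-methyl-2H-pyran-2-one (target), via Mannich base 18 (not isolated), via quinone methide 19 (not isolated)
Conditions: 11, 17 (1.05 equiv), CH2Cl2, 0 °C to rt; then 16 (1.1 equiv), MeCN, 80 °C
Reagents that add atoms: N,N-dimethylmethyleneiminium iodide (17), C[N+](C)=C.[I-]
Why: Mannich reaction at C8, the only free ring position of 11, gives the phenolic Mannich base, which on warming should lose dimethylamine to an ortho-quinone methide that C3 of pyranone 16 traps by Michael addition (the Mannich/retro-Mannich alkylation used for methylene-bridged acylphloroglucinol–pyranone dimers); all of 11 is aminomethylated before 16 is added, so no homodimer should arise.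

**Compound list**
1 | phloroglucinol (benzene-1,3,5-triol) | Oc1cc(O)cc(O)c1 | starting material
2 | 2-methylpropanoyl chloride | CC(C)C(Cl)=O | starting material
3 | 2-methyl-1-(2,4,6-trihydroxyphenyl)propan-1-one | CC(C)C(=O)c1c(O)cc(O)cc1O | intermediate
4 | ethyl 2-bromo-2-methylpropanoate | CCOC(=O)C(C)(C)Br | starting material
5 | ethyl 2-[3,5-dihydroxy-4-(2-methylpropanoyl)phenoxy]-2-methylpropanoate | CCOC(=O)C(C)(C)Oc1cc(O)c(C(=O)C(C)C)c(O)c1 | intermediate
6 | lithium hydroxide | [Li+].[OH-] | starting material
7 | 2-[3,5-dihydroxy-4-(2-methylpropanoyl)phenoxy]-2-methylpropanoic acid | OC(=O)C(C)(C)Oc1cc(O)c(C(=O)C(C)C)c(O)c1 | intermediate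
8 | N-hydroxyphthalimide | ON1C(=O)c2ccccc2C1=O | starting material
9 | 1,3-dioxoisoindolin-2-yl 2-[3,5-dihydroxy-4-(2-methylpropanoyl)phenoxy]-2-methylpropanoate | CC(C)C(=O)c1c(O)cc(OC(C)(C)C(=O)ON2C(=O)c3ccccc3C2=O)cc1O | intermediate
10 | acetylene | C#C | starting material
11 | 1-(5,7-dihydroxy-2,2-dimethyl-2H-chromen-6-yl)-2-methylpropan-1-one | CC(C)C(=O)c1c(O)cc2OC(C)(C)C=Cc2c1O | intermediate
12 | pentan-3-one | CCC(=O)CC | starting material
13 | trimethylsilyl trifluoromethanesulfonate | C[Si](C)(C)OS(=O)(=O)C(F)(F)F | starting material
14 | (Z)-trimethyl(pent-2-en-3-yloxy)silane (expected major isomer; the E isomer reacts alike) | C/C=C(/CC)O[Si](C)(C)C | intermediate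
15 | malonyl dichloride | ClC(=O)CC(Cl)=O | starting material
16 | 6-ethyl-4-hydroxy-5-methyl-2H-pyran-2-one | CCc1oc(=O)cc(O)c1C | intermediate
17 | N,N-dimethylmethyleneiminium iodide (Eschenmoser's salt) | C[N+](C)=C.[I-] | starting material
18 | 1-{8-[(dimethylamino)methyl]-5,7-dihydroxy-2,2-dimethyl-2H-chromen-6-yl}-2-methylpropan-1-one | CC(C)C(=O)c1c(O)c(CN(C)C)c2OC(C)(C)C=Cc2c1O | intermediate (not isolated)
19 | 5-hydroxy-2,2-dimethyl-8-methylidene-6-(2-methylpropanoyl)-2H-chromen-7(8H)-one (ortho-quinone methide) | CC(C)C(=O)C1=C(O)C2=C(OC(C)(C)C=C2)C(=C)C1=O | intermediate (not isolated)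
20 | 6-ethyl-3-{[5,7-dihydroxy-2,2-dimethyl-6-(2-methylpropanoyl)-2H-chromen-8-yl]methyl}-4-hydroxy-5-methyl-2H-pyran-2-one | CCc1oc(=O)c(Cc2c(O)c(C(=O)C(C)C)c(O)c3c2OC(C)(C)C=C3)c(O)c1C | target

**Step count:** 8 steps in total. The longest linear sequence is 6 steps (steps 1, 2, 3, 4, 5 and 8); the pyranone branch is steps 6 and 7.

**Steps most likely to fail**

Step 5 (Proposed new method). The addition of the tertiary α-aryloxyalkyl radical to acetylene is slow, so its oxidation to the oxocarbenium ion (which would hydrolyze back toward the phenol) or hydrogen transfer to the radical intermediates may outrun the annulation. The fallback uses known chemistry and sets out from 3. O-alkylation of its para hydroxyl with 3-chloro-3-methylbut-1-yne (K2CO3, catalytic KI, acetone, reflux) should give the aryl propargyl ether 1-[2,6-dihydroxy-4-(2-methylbut-3-yn-2-yloxy)phenyl]-2-methylpropan-1-one F1. Heating F1 in N,N-diethylaniline (about 180 °C) should effect the aromatic propargyl Claisen rearrangement, 1,5-hydrogen shift and oxa-6π electrocyclization, again giving a single chromene by symmetry. The fallback comes back to the route at 11 and replaces steps 2 to 5.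

Step 8. The aminomethyl group may scramble by retro-Mannich reaction, which would lead to methylene-bridged homodimers, and the acid set free may degrade the chromene. The fallback sets out from 11. Vilsmeier–Haack formylation at C8 (POCl3, DMF, 0 °C; then aqueous NaOAc) should give 5,7-dihydroxy-2,2-dimethyl-6-(2-methylpropanoyl)-2H-chromene-8-carbaldehyde F2. Three-component reductive alkylation of pyranone 16 with F2 and Hantzsch ester (L-proline catalyst, CH2Cl2, rt) then proceeds by Knoevenagel condensation and conjugate hydride transfer. The one-carbon unit is bound to the chromene throughout, so no homodimer can form. The fallback comes back to the route at 20.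

Step 2. The para phenoxide is a weakly nucleophilic vinylogous carboxylate, so substitution at the tertiary carbon may be sluggish, with elimination of the bromo ester and alkylation of a second hydroxyl competing. The fallback sets out from 1. Mono-O-alkylation of phloroglucinol (in excess) with 4 (K2CO3, DMF, 60 °C) should give ethyl 2-(3,5-dihydroxyphenoxy)-2-methylpropanoate F3. Friedel–Crafts acylation of F3 with 2 (AlCl3, CH2Cl2/PhNO2) should then occur between the two free hydroxyls, since the bulky tertiary ether disfavors the two positions next to it. The fallback comes back to the route at 5.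

**Further compounds**
F1 | step 5 | 1-[2,6-dihydroxy-4-(2-methylbut-3-yn-2-yloxy)phenyl]-2-methylpropan-1-one | CC(C)C(=O)c1c(O)cc(OC(C)(C)C#C)cc1O
F2 | step 8 | 5,7-dihydroxy-2,2-dimethyl-6-(2-methylpropanoyl)-2H-chromene-8-carbaldehyde | CC(C)C(=O)c1c(O)c(C=O)c2OC(C)(C)C=Cc2c1O
F3 | step 2 | ethyl 2-(3,5-dihydroxyphenoxy)-2-methylpropanoate | CCOC(=O)C(C)(C)Oc1cc(O)cc(O)c1
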